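## Structural features

The target is a (2S)-flavanone: benzene ring A is fused through C4a and C8a to dihydropyranone ring C (O1, C2, C3, C4=O), and a 4-hydroxyphenyl ring B sits on C2. Ring A is fully differentiated: O1 at C8a, a C-bound (E)-geranyl chain at C8, an O-geranyl ether at C7, a free hydroxyl at C5 hydrogen-bonded to the C4 ketone, and hydrogen only at C6. C2 is the only stereocentre, so there is no relative configuration to control, but it is benzylic to an electron-rich ring, bears O1 and lies beta to the ketone. It can therefore be lost under base, by beta-elimination of the O1 phenoxide to the 2'-hydroxychalcone and reclosure, and under acid, by benzylic ionisation. The two geranyl groups bring four trisubstituted alkenes and an allyl aryl ether, which exclude hydrogenolysis, strong protic or Lewis acids, electrophilic oxidants and prolonged heating. The real difficulties are the regiochemistry of ring A (geranyl at C8 and not C6, so the more hindered of the two ortho-oxygens must become O1) and setting C2 so that neither acid nor base is needed afterwards. The key step exploits the position of C3 and C4 between the aryl ketone carbon and the C2–O1 ether: with C4 held as the enol silane of an acetyl group and a vinyl group on C2, metathesis forms C3=C4 and closes ring C, and the ketone appears on desilylation.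

## Logic of the disconnections

**16 to 14.** Only Si–O bonds are cut: the enol silane at C4 and the aryl silyl ethers at O5 and O4'. All three are chosen to be fluoride-labile so that one buffered operation gives 16 through transient 15. An acetal at O5 was rejected, because the acid needed to cleave an aryl acetal is not mild and would meet the O-geranyl ether and four trisubstituted alkenes. The demand on the forward step is a fluoride source buffered well enough that no enolate or phenoxide lives long enough to open ring C.

**14 to 13.** The C3=C4 bond is cut, which opens ring C. C2 becomes an ordinary allylic ether carbon bearing a vinyl group, and C4 becomes the enol silane carbon of an acetyl group. The gain is that the ring and the ketone oxidation level are reached without aldol, oxidation or base. The demand is that the catalyst engage only the vinyl group and the enol silane among six alkenes and leave C2 alone.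

**13 to 12.** The enol O–Si bond is cut, giving back the methyl ketone. The gain is a stable, purifiable ketone as the storage point. The forward step must enolise without ionising the benzylic, allylic aryl ether.

**12 to 6 and 10.** The O1–C2 bond is cut. This is the convergent cut: it separates the ring A half from the ring B half and is the place where the only stereocentre is set, by asymmetric allylic etherification of the phenoxide 11 derived from 6. The demand is heavy: the reacting oxygen is flanked by the acetyl group and the geranyl methylene, so every other oxygen must be blocked, and the catalyst must give the branched ether on one face. Triisopropylsilyl is used on both phenols so that phenoxide and the methoxide released from 10 cannot strip or shuffle silicon.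

**10 to 9, 8 and 7.** Only functional groups change: carbonate from allylic alcohol, alcohol from ester, silyl ether from phenol. The (E)-alkene of 7 is carried through unchanged, and the forward steps are routine.

**6 to 5.** The O–Si bond at the C6 oxygen of the acetophenone (O5 of the target) is cut. This is where the two ortho-hydroxyls of 5 are told apart; the forward step relies on the hydroxyl next to the geranyl methylene being the more shielded.

**5 to 3 and 4.** The O–C bond of the geranyl ether is cut. The hydroxyl para to the acetyl group is the most acidic and the only unchelated one. The forward step must be O-selective, since the free ring carbon of 3 is nucleophilic towards allylic halides.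

**3 to 1 and 2.** The aryl C–C bond to the geranyl chain is cut, leading to two commercial materials. The forward step must favour mono-C-alkylation over O-alkylation and double alkylation; the symmetry of 1 removes any regiochemical question at this stage.

## Other disconnections considered

**Alternative 1:** The cut removes ring A altogether. C8–C8a and C6–C7 are disconnected, and C8a–C4a is traced to the ring bond of a cyclobutenone. In the forward direction, cyclobutenone A1 is heated with siloxyalkyne A2. A four-electron ring opening gives a vinylketene, which adds regioselectively to the electron-rich alkyne; a second ring opening and a six-electron electrocyclisation, then tautomerisation, give phenol A3.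
- In its favour: each ring A position is fixed by the partner it came from, and the free phenol of A3 is necessarily O1, next to the geranyl carbon. On ring A regiocontrol this alternative is the better plan, since the chosen route relies on selective alkylation and silylation in steps 1 to 3.
- Against it: A1 carries the whole C2–C4 chain with its stereocentre and A2 is a sensitive ynol ether with a skipped enyne; both need several steps. The thermal cascade exposes the geranyl alkenes to heat.
- After A3, the C5 and C7 oxygens carry the same silyl group and must still be told apart. Ring C must be closed by displacement at C2 with inversion at an electron-rich benzylic carbon, where ionisation threatens the configuration. C4 must then be oxidised from the carbinol level.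
- Comparison: on mechanism the two are equal in setting C2 early by asymmetric synthesis, but the chosen plan never breaks a bond at C2 after making it. On step economy the chosen plan needs one step after its key step and ten in all; the alternative needs at least five after A3 and more before it.

**Alternative 2:** The cut is C4a–C5, so ring A is built on a preformed ring C. In the forward direction, a strong non-nucleophilic base converts dihydropyranone A4 into its extended enolate. C4a attacks the terminal ester, and loss of methoxide and enolisation give the phloroglucinol ring of A5.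
- In its favour: the C8 geranyl position is fixed by the chain, ring A needs no protecting groups, and A5 is two steps from the target (O-geranylation at the unchelated C7 hydroxyl, then desilylation). On ring A regiocontrol it is the better plan, and on the endgame it is about equal to the chosen plan.
- Against it: the most acidic protons of A4 are those between the ketone and the ester, not the one needed for the extended enolate, so a polyanion and excess base are required. C2, already in place, sits beta to a carbonyl with O1 as leaving group throughout, so base-mediated opening and reclosure of ring C can racemise it.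
- A4 itself needs an asymmetric pyranone synthesis and a site-selective chain geranylation.
- Comparison: the chosen plan closes its ring under neutral ruthenium catalysis and meets fluoride only when buffered. Total step counts are probably similar, but the risk to the stereocentre is higher in the alternative.

**Alternative 3:** The cut is O1–C8a. In the forward direction, the alkoxide of (S)-beta-hydroxy ketone A6 displaces fluoride ortho to the ketone, an intramolecular nucleophilic aromatic substitution that closes ring C and gives A7.
- In its favour: the fluorine marks without ambiguity which ring carbon becomes C8a. This is better than distinguishing two hydroxyls by steric hindrance as in step 3. The C2–O bond is never broken, so configuration is carried with retention; on this point it is the equal of the chosen plan.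
- Against it: a beta-hydroxy ketone under the base needed for the substitution can undergo retro-aldol cleavage or dehydration to the chalcone, and the product flavanone is itself base-labile.
- A7 carries three identical acetal groups. Their acidic removal frees the C7 hydroxyl next to the C8 geranyl alkene, which invites acid-promoted cyclisation onto that alkene. The C7 oxygen must then be geranylated selectively in the presence of the C4' and C5 hydroxyls.
- Comparison: two or three delicate steps follow its key step against one for the chosen plan, and the fluorinated ring A needs its own multi-step synthesis. Overall length would be similar or greater.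

Key step: step 9

## Remarks before the route

- Abbreviations: geranyl = (2E)-3,7-dimethylocta-2,6-dien-1-yl; TIPS = triisopropylsilyl; TBS = tert-butyldimethylsilyl. Flavanone numbering is used for ring positions, acetophenone numbering for open-chain intermediates.
- Assumption on the chemistry: the (Sa,Sc,Sc) phosphoramidite is assigned to the (S)-ether by the usual facial model for aryl-substituted allyl carbonates and oxygen nucleophiles; the antipodal ligand is equally available if the sense is the reverse.
- Assumption on materials: the cinnamate is bought as its methyl ester; starting from the free acid would add one esterification.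

## Route

Step 1
Reactants: 1 2,4,6-trihydroxyacetophenone; 2 geranyl bromide
Product: 3 1-(3-geranyl-2,4,6-trihydroxyphenyl)ethanone
Conditions: 2 (1.0 equiv), K2CO3 (1.0 equiv), acetone, reflux
Reagents that add atoms: none
Why: Phenoxide C-alkylation: the mono-anion of the acylphloroglucinol reacts as a vinylogous enolate at the ring carbon between two oxygens with the soft allylic bromide, and a weak base with one equivalent of 2 limits O-alkylation and double alkylation. Displacement at the primary carbon keeps the (E)-alkene.

Step 2
Reactants: 3 1-(3-geranyl-2,4,6-trihydroxyphenyl)ethanone; 4 geraniol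
Product: 5 1-[3-geranyl-4-(geranyloxy)-2,6-dihydroxyphenyl]ethanone
Conditions: 4 (1.05 equiv), PPh3, DIAD, THF, 0 °C → rt
Reagents that add atoms: none
Why: Mitsunobu etherification: the C4 hydroxyl, para to the acetyl group, is the most acidic and the only one not hydrogen-bonded to the ketone, so it should be the one alkylated. The neutral conditions avoid the ring C-alkylation that a phenoxide and an allylic bromide would give, and substitution at the primary carbon of 4 keeps the (E)-geometry.

Step 3
Reactants: 5 1-[3-geranyl-4-(geranyloxy)-2,6-dihydroxyphenyl]ethanone
Product: 6 1-[3-geranyl-4-(geranyloxy)-2-hydroxy-6-(triisopropylsilyloxy)phenyl]ethanone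
Conditions: TIPSCl (1.1 equiv), imidazole, DMF, 0 °C → rt
Reagents that add atoms: triisopropylsilyl chloride, CC(C)[Si](Cl)(C(C)C)C(C)C
Why: Silylation of a phenol: the C6 hydroxyl has only hydrogen as its other neighbour, whereas the C2 hydroxyl is shielded by the geranyl methylene, so the bulky silyl group should go to C6 and stop there. This leaves free the hindered, chelated oxygen that must become O1.

Step 4
Reactants: 7 methyl (E)-4-hydroxycinnamate
Product: 8 methyl (E)-4-(triisopropylsilyloxy)cinnamate
Conditions: TIPSCl, imidazole, DMF, rt
Reagents that add atoms: triisopropylsilyl chloride, CC(C)[Si](Cl)(C(C)C)C(C)C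
Why: Silylation of a phenol; the TIPS ether tolerates hydride, phenoxide and methoxide in the following steps and is cleaved by fluoride at the end.

Step 5
Reactants: 8 methyl (E)-4-(triisopropylsilyloxy)cinnamate
Product: 9 (E)-3-[4-(triisopropylsilyloxy)phenyl]prop-2-en-1-ol
Conditions: i-Bu2AlH (2.3 equiv), CH2Cl2, −78 → 0 °C; aq. potassium sodium tartrate
Reagents that add atoms: none
Why: 1,2-Reduction of an alpha,beta-unsaturated ester to the allylic alcohol by the aluminium hydride at low temperature, which leaves the (E)-alkene and the aryl silyl ether untouched.

Step 6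
Reactants: 9 (E)-3-[4-(triisopropylsilyloxy)phenyl]prop-2-en-1-ol
Product: 10 methyl (E)-3-[4-(triisopropylsilyloxy)phenyl]prop-2-enyl carbonate
Conditions: ClCO2Me, pyridine, CH2Cl2, 0 °C
Reagents that add atoms: methyl chloroformate, COC(=O)Cl
Why: Acylation of the primary allylic alcohol gives the linear methyl carbonate, the usual leaving group for iridium allyl chemistry.

Step 7
Reactants: 6 1-[3-geranyl-4-(geranyloxy)-2-hydroxy-6-(triisopropylsilyloxy)phenyl]ethanone; 10 methyl (E)-3-[4-(triisopropylsilyloxy)phenyl]prop-2-enyl carbonate
Product: 12 1-{3-geranyl-4-(geranyloxy)-2-[(1S)-1-(4-triisopropylsilyloxyphenyl)prop-2-enyloxy]-6-(triisopropylsilyloxy)phenyl}ethanone, via lithium phenoxide 11 (not isolated)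
Conditions: LiN(SiMe3)2 (1.0 equiv), THF, −78 → 0 °C; then 10 (1.3 equiv), [Ir(cod)Cl]2 (2 mol%), (Sa,Sc,Sc)-O,O'-(1,1'-binaphthalene-2,2'-diyl) N,N-bis(1-phenylethyl)phosphoramidite (4 mol%, preactivated with n-PrNH2), THF, rt → 40 °C
Reagents that add atoms: none
Why: Iridium-catalysed asymmetric allylic etherification: the cyclometallated iridium phosphoramidite complex ionises 10 to an allyl complex, and the phenoxide attacks its aryl-bearing terminus from the face away from the metal to give the branched ether. The ligand configuration fixes which face is attacked and so should set C2 as S; only the phenol is deprotonated by one equivalent of amide, and the ortho positions of the phenoxide are blocked against C-allylation.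

Step 8
Reactants: 12 1-{3-geranyl-4-(geranyloxy)-2-[(1S)-1-(4-triisopropylsilyloxyphenyl)prop-2-enyloxy]-6-(triisopropylsilyloxy)phenyl}ethanone
Product: 13 tert-butyl{1-[3-geranyl-4-(geranyloxy)-2-[(1S)-1-(4-triisopropylsilyloxyphenyl)prop-2-enyloxy]-6-(triisopropylsilyloxy)phenyl]ethenyloxy}dimethylsilane
Conditions: TBSOTf (1.3 equiv), Et3N (3 equiv), CH2Cl2, −78 → 0 °C
Reagents that add atoms: tert-butyldimethylsilyl trifluoromethanesulfonate, CC(C)(C)[Si](C)(C)OS(=O)(=O)C(F)(F)F
Why: Soft enolisation: the silyl triflate activates the ketone and triethylamine removes a methyl proton, giving the only possible enol silane. Excess amine and low temperature protect the benzylic allylic ether, and C2 is not involved.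

Step 9
Reactants: 13 tert-butyl{1-[3-geranyl-4-(geranyloxy)-2-[(1S)-1-(4-triisopropylsilyloxyphenyl)prop-2-enyloxy]-6-(triisopropylsilyloxy)phenyl]ethenyloxy}dimethylsilane
Product: 14 (2S)-4-(tert-butyldimethylsilyloxy)-8-geranyl-7-(geranyloxy)-5-(triisopropylsilyloxy)-2-[4-(triisopropylsilyloxy)phenyl]-2H-chromene
Conditions: RuCl2(=CHPh)(PCy3)(H2IMes) (second-generation Grubbs catalyst, 5–10 mol%), degassed benzene (0.01 M), 50 °C, argon purge
Reagents that add atoms: none
Why: Ring-closing olefin metathesis between a terminal alkene and a silyl enol ether, a known route to cyclic enol silanes and closest in type to the closure of allyl 2-vinylaryl ethers to 2H-chromenes. The ruthenium benzylidene exchanges first with the only monosubstituted alkene, the vinyl group on C2, to give a new alkylidene at the future C3. This alkylidene adds intramolecularly across the enol silane C=C with ruthenium on the unhindered CH2 and carbon on the siloxy-bearing carbon; cycloreversion of the ruthenacyclobutane forms C3=C4, closes six-membered ring C and releases Ru=CH2, which leaves as ethylene on the next turnover. The ring is thus closed by a [2+2] cycloaddition and cycloreversion pair between two groups held ortho to each other on ring A, and the twist of the 2,6-disubstituted enol silane keeps its CH2 end near the vinyl group. No stereocentre is formed; C2 should keep its S configuration because none of its four bonds takes part and the neutral conditions at 50 °C offer no path for ionisation or for electrocyclic opening of the product. The selectivity needed is chemoselectivity among six alkenes. Initiation is secured by the single terminal vinyl group and closure by the free CH2 terminus of the enol silane and six-membered ring formation, whereas any of the four trisubstituted geranyl alkenes would need ruthenium at a fully substituted carbon, would expel a disubstituted alkylidene, and at best (the 2',3'-alkene of the C8 chain) would close a seven-membered ring. Removal of ethylene drives the reaction forward.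

Step 10
Reactants: 14 (2S)-4-(tert-butyldimethylsilyloxy)-8-geranyl-7-(geranyloxy)-5-(triisopropylsilyloxy)-2-[4-(triisopropylsilyloxy)phenyl]-2H-chromene
Product: 16 (2S)-8-geranyl-7-(geranyloxy)-5-hydroxy-2-(4-hydroxyphenyl)chroman-4-one, via bis(triisopropylsilyl) flavanone 15 (not isolated)
Conditions: Bu4NF (4 equiv), AcOH (5 equiv), THF, 0 °C → rt
Reagents that add atoms: none
Why: Fluoride-mediated desilylation buffered by acetic acid: the enol silane is cleaved first and protonated at C3 to the ketone, then the two aryl silyl ethers fall, the one at O5 helped by the new hydrogen bond to C4=O. The buffer keeps enolate and phenoxide concentrations low, so ring C should not open to the chalcone and C2 should stay S; the geranyl groups see neither acid nor oxidant.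

## Compound list

1 | 2,4,6-trihydroxyacetophenone | CC(=O)c1c(O)cc(O)cc1O | starting material
2 | geranyl bromide | CC(C)=CCC/C(C)=C/CBr | starting material
3 | 1-(3-geranyl-2,4,6-trihydroxyphenyl)ethanone | CC(=O)c1c(O)cc(O)c(C/C=C(\C)CCC=C(C)C)c1O | intermediate
4 | geraniol | CC(C)=CCC/C(C)=C/CO | starting material
5 | 1-[3-geranyl-4-(geranyloxy)-2,6-dihydroxyphenyl]ethanone | CC(=O)c1c(O)cc(OC/C=C(\C)CCC=C(C)C)c(C/C=C(\C)CCC=C(C)C)c1O | intermediate
6 | 1-[3-geranyl-4-(geranyloxy)-2-hydroxy-6-(triisopropylsilyloxy)phenyl]ethanone | CC(=O)c1c(O[Si](C(C)C)(C(C)C)C(C)C)cc(OC/C=C(\C)CCC=C(C)C)c(C/C=C(\C)CCC=C(C)C)c1O | intermediate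
7 | methyl (E)-4-hydroxycinnamate | COC(=O)/C=C/c1ccc(O)cc1 | starting material
8 | methyl (E)-4-(triisopropylsilyloxy)cinnamate | COC(=O)/C=C/c1ccc(O[Si](C(C)C)(C(C)C)C(C)C)cc1 | intermediate
9 | (E)-3-[4-(triisopropylsilyloxy)phenyl]prop-2-en-1-ol | OC/C=C/c1ccc(O[Si](C(C)C)(C(C)C)C(C)C)cc1 | intermediate
10 | methyl (E)-3-[4-(triisopropylsilyloxy)phenyl]prop-2-enyl carbonate | COC(=O)OC/C=C/c1ccc(O[Si](C(C)C)(C(C)C)C(C)C)cc1 | intermediate
11 | lithium 2-acetyl-6-geranyl-5-(geranyloxy)-3-(triisopropylsilyloxy)phenoxide | CC(=O)c1c(O[Si](C(C)C)(C(C)C)C(C)C)cc(OC/C=C(\C)CCC=C(C)C)c(C/C=C(\C)CCC=C(C)C)c1[O-].[Li+] | intermediate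
12 | 1-{3-geranyl-4-(geranyloxy)-2-[(1S)-1-(4-triisopropylsilyloxyphenyl)prop-2-enyloxy]-6-(triisopropylsilyloxy)phenyl}ethanone | CC(=O)c1c(O[Si](C(C)C)(C(C)C)C(C)C)cc(OC/C=C(\C)CCC=C(C)C)c(C/C=C(\C)CCC=C(C)C)c1O[C@H](c1ccc(O[Si](C(C)C)(C(C)C)C(C)C)cc1)C=C | intermediate
13 | tert-butyl{1-[3-geranyl-4-(geranyloxy)-2-[(1S)-1-(4-triisopropylsilyloxyphenyl)prop-2-enyloxy]-6-(triisopropylsilyloxy)phenyl]ethenyloxy}dimethylsilane | C=C(O[Si](C)(C)C(C)(C)C)c1c(O[Si](C(C)C)(C(C)C)C(C)C)cc(OC/C=C(\C)CCC=C(C)C)c(C/C=C(\C)CCC=C(C)C)c1O[C@H](c1ccc(O[Si](C(C)C)(C(C)C)C(C)C)cc1)C=C | intermediate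
14 | (2S)-4-(tert-butyldimethylsilyloxy)-8-geranyl-7-(geranyloxy)-5-(triisopropylsilyloxy)-2-[4-(triisopropylsilyloxy)phenyl]-2H-chromene | CC(C)=CCC/C(C)=C/COc1cc(O[Si](C(C)C)(C(C)C)C(C)C)c2c(c1C/C=C(\C)CCC=C(C)C)O[C@H](c1ccc(O[Si](C(C)C)(C(C)C)C(C)C)cc1)C=C2O[Si](C)(C)C(C)(C)C | intermediate
15 | (2S)-8-geranyl-7-(geranyloxy)-5-(triisopropylsilyloxy)-2-[4-(triisopropylsilyloxy)phenyl]chroman-4-one | CC(C)=CCC/C(C)=C/COc1cc(O[Si](C(C)C)(C(C)C)C(C)C)c2c(c1C/C=C(\C)CCC=C(C)C)O[C@H](c1ccc(O[Si](C(C)C)(C(C)C)C(C)C)cc1)CC2=O | intermediate
16 | (2S)-8-geranyl-7-(geranyloxy)-5-hydroxy-2-(4-hydroxyphenyl)chroman-4-one | CC(C)=CCC/C(C)=C/COc1cc(O)c2c(c1C/C=C(\C)CCC=C(C)C)O[C@H](c1ccc(O)cc1)CC2=O | target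

## Step count and least certain steps

Total step count: 10. Longest linear sequence: 7 steps (steps 1, 2, 3, 7, 8, 9 and 10 from 1); the three-step branch from 7 (steps 4 to 6) joins at step 7.

**Step 9 (key step).** The closure may be outrun by metathesis onto the 2',3'-alkene of the C8 geranyl chain (seven-membered ring), or turnover may be slow on the crowded, electron-rich enol silane. In the second case the catalyst decays to ruthenium hydrides that move the allyl ether double bond into conjugation with oxygen, which would erase C2. The fallback abandons metathesis and sets C2 by conjugate arylation. It sets out from 6: condensation with Me2NCH(OMe)2 should give the enaminone (E)-3-(dimethylamino)-1-[3-geranyl-4-(geranyloxy)-2-hydroxy-6-(triisopropylsilyloxy)phenyl]prop-2-en-1-one F1. Mild acid should close this with loss of dimethylamine to 8-geranyl-7-(geranyloxy)-5-(triisopropylsilyloxy)-4H-chromen-4-one F2. Asymmetric 1,4-addition of commercial [4-(tert-butyldimethylsilyloxy)phenyl]boronic acid, catalysed by [RhOH(cod)]2 and an electron-poor axially chiral biaryl bisphosphine (the antipode chosen for the 2S product) in aqueous toluene, should then give (2S)-2-[4-(tert-butyldimethylsilyloxy)phenyl]-8-geranyl-7-(geranyloxy)-5-(triisopropylsilyloxy)chroman-4-one F3. Buffered fluoride as in step 10 brings the fallback back to the route at 16.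

**Step 7.** The phenoxide is chelated to the ketone and flanked on both sides, so attack on the allyl complex may be slow enough for linear ether formation or carbonate exchange to compete. The product, an electron-rich benzylic ether with a stabilised aryloxide as leaving group, may also re-ionise on the catalyst, with branched-to-linear drift and erosion of enantiopurity. The fallback makes the same bond by substitution with inversion. Commercial 3-chloro-1-(4-hydroxyphenyl)propan-1-one is silylated to 3-chloro-1-[4-(triisopropylsilyloxy)phenyl]propan-1-one F4. Corey–Bakshi–Shibata reduction with the (S)-oxazaborolidine and BH3·SMe2 should give (1R)-3-chloro-1-[4-(triisopropylsilyloxy)phenyl]propan-1-ol F5. A Mitsunobu reaction of F5 with 6 (PPh3, DIAD) should give, with inversion, 1-{2-[(1S)-3-chloro-1-(4-triisopropylsilyloxyphenyl)propoxy]-3-geranyl-4-(geranyloxy)-6-(triisopropylsilyloxy)phenyl}ethanone F6. Displacement of chloride by preformed PhSeNa gives 1-{3-geranyl-4-(geranyloxy)-2-[(1S)-3-(phenylselanyl)-1-(4-triisopropylsilyloxyphenyl)propoxy]-6-(triisopropylsilyloxy)phenyl}ethanone F7. Oxidation with H2O2 and pyridine and selenoxide syn-elimination return to the route at 12.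

**Step 3.** Silylation may occur at the wrong ortho-hydroxyl or at both, because the two differ only in one neighbour; the wrong isomer would carry through to the 6-geranyl series. The fallback makes the regiochemistry a consequence of bond formation. It sets out from 1: a Mitsunobu reaction with 4 gives the symmetric 1-[4-(geranyloxy)-2,6-dihydroxyphenyl]ethanone F8, whose mono-silylation (TIPSCl, imidazole) has no regiochemical question and gives 1-[4-(geranyloxy)-2-hydroxy-6-(triisopropylsilyloxy)phenyl]ethanone F9. C-Alkylation of the sodium phenoxide of F9 (NaH) with 2 in toluene, which in a non-polar medium goes ortho to the oxygen–metal bond, places the geranyl group next to the free hydroxyl and returns to the route at 6.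

**Step 1.** O-Alkylation and double alkylation compete with mono-C-alkylation, because the product is as nucleophilic as the starting material. The fallback changes the electrophile and the mechanism: a Friedel–Crafts-type alkylation of 1 with 4 and BF3·OEt2 in dioxane at room temperature. It generates no phenoxide and so cannot O-alkylate, and it is stopped at partial conversion to limit cyclisation of the chain. It sets out from 1 and 4 and comes back at 3, with no new compound.

**Step 10.** If the buffer is not effective, the enolate set free from the enol silane, or the phenoxides, may open ring C by beta-elimination and reclose it without control, racemising C2. The aryl TIPS ethers may also be cleaved only slowly. The fallback separates the two events and uses no basic species. It sets out from 14: aqueous acetic acid in THF should hydrolyse only the enol silane, and 15 is isolated. HF·pyridine buffered with pyridine in THF then removes the two aryl silyl ethers and returns to the route at 16.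

## Further compounds

F1 | step 9 | (E)-3-(dimethylamino)-1-[3-geranyl-4-(geranyloxy)-2-hydroxy-6-(triisopropylsilyloxy)phenyl]prop-2-en-1-one | CN(C)/C=C/C(=O)c1c(O[Si](C(C)C)(C(C)C)C(C)C)cc(OC/C=C(\C)CCC=C(C)C)c(C/C=C(\C)CCC=C(C)C)c1O
F2 | step 9 | 8-geranyl-7-(geranyloxy)-5-(triisopropylsilyloxy)-4H-chromen-4-one | CC(C)=CCC/C(C)=C/COc1cc(O[Si](C(C)C)(C(C)C)C(C)C)c2c(c1C/C=C(\C)CCC=C(C)C)OC=CC2=O
F3 | step 9 | (2S)-2-[4-(tert-butyldimethylsilyloxy)phenyl]-8-geranyl-7-(geranyloxy)-5-(triisopropylsilyloxy)chroman-4-one | CC(C)=CCC/C(C)=C/COc1cc(O[Si](C(C)C)(C(C)C)C(C)C)c2c(c1C/C=C(\C)CCC=C(C)C)O[C@H](c1ccc(O[Si](C)(C)C(C)(C)C)cc1)CC2=O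
F4 | step 7 | 3-chloro-1-[4-(triisopropylsilyloxy)phenyl]propan-1-one | O=C(CCCl)c1ccc(O[Si](C(C)C)(C(C)C)C(C)C)cc1
F5 | step 7 | (1R)-3-chloro-1-[4-(triisopropylsilyloxy)phenyl]propan-1-ol | O[C@H](CCCl)c1ccc(O[Si](C(C)C)(C(C)C)C(C)C)cc1
F6 | step 7 | 1-{2-[(1S)-3-chloro-1-(4-triisopropylsilyloxyphenyl)propoxy]-3-geranyl-4-(geranyloxy)-6-(triisopropylsilyloxy)phenyl}ethanone | CC(=O)c1c(O[Si](C(C)C)(C(C)C)C(C)C)cc(OC/C=C(\C)CCC=C(C)C)c(C/C=C(\C)CCC=C(C)C)c1O[C@H](c1ccc(O[Si](C(C)C)(C(C)C)C(C)C)cc1)CCCl
F7 | step 7 | 1-{3-geranyl-4-(geranyloxy)-2-[(1S)-3-(phenylselanyl)-1-(4-triisopropylsilyloxyphenyl)propoxy]-6-(triisopropylsilyloxy)phenyl}ethanone | CC(=O)c1c(O[Si](C(C)C)(C(C)C)C(C)C)cc(OC/C=C(\C)CCC=C(C)C)c(C/C=C(\C)CCC=C(C)C)c1O[C@H](c1ccc(O[Si](C(C)C)(C(C)C)C(C)C)cc1)CC[Se]c1ccccc1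
F8 | step 3 | 1-[4-(geranyloxy)-2,6-dihydroxyphenyl]ethanone | CC(=O)c1c(O)cc(OC/C=C(\C)CCC=C(C)C)cc1O
F9 | step 3 | 1-[4-(geranyloxy)-2-hydroxy-6-(triisopropylsilyloxy)phenyl]ethanone | CC(=O)c1c(O)cc(OC/C=C(\C)CCC=C(C)C)cc1O[Si](C(C)C)(C(C)C)C(C)C
F0 | step 1 | none | none
F0 | step 10 | none | none
A1 | alternative 1 | 4-{(3R)-1-(tert-butyldimethylsilyloxy)-3-[4-(tert-butyldimethylsilyloxy)phenyl]-3-(triethylsilyloxy)propyl}-3-(triisopropylsilyloxy)cyclobut-2-en-1-one | O=C1C=C(O[Si](C(C)C)(C(C)C)C(C)C)C1C(O[Si](C)(C)C(C)(C)C)C[C@@H](O[Si](CC)(CC)CC)c1ccc(O[Si](C)(C)C(C)(C)C)cc1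
A2 | alternative 1 | {[(4E)-5,9-dimethyldeca-4,8-dien-1-yn-1-yl]oxy}triisopropylsilane | CC(C)=CCC/C(C)=C/CC#CO[Si](C(C)C)(C(C)C)C(C)C
A3 | alternative 1 | 2-geranyl-3,5-bis(triisopropylsilyloxy)-6-[(3R)-1-(tert-butyldimethylsilyloxy)-3-(triethylsilyloxy)-3-(4-tert-butyldimethylsilyloxyphenyl)propyl]phenol | Oc1c(C/C=C(\C)CCC=C(C)C)c(O[Si](C(C)C)(C(C)C)C(C)C)cc(O[Si](C(C)C)(C(C)C)C(C)C)c1C(O[Si](C)(C)C(C)(C)C)C[C@@H](O[Si](CC)(CC)CC)c1ccc(O[Si](C)(C)C(C)(C)C)cc1
A4 | alternative 2 | methyl (6E)-7,11-dimethyl-3-oxo-4-{(2S)-4-oxo-2-[4-(triisopropylsilyloxy)phenyl]-3,4-dihydro-2H-pyran-6-yl}dodeca-6,10-dienoate | COC(=O)CC(=O)C(C/C=C(\C)CCC=C(C)C)C1=CC(=O)C[C@@H](c2ccc(O[Si](C(C)C)(C(C)C)C(C)C)cc2)O1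
A5 | alternative 2 | (2S)-8-geranyl-5,7-dihydroxy-2-[4-(triisopropylsilyloxy)phenyl]chroman-4-one | Oc1cc(O)c2c(c1C/C=C(\C)CCC=C(C)C)O[C@H](c1ccc(O[Si](C(C)C)(C(C)C)C(C)C)cc1)CC2=O
A6 | alternative 3 | (3S)-1-[2-fluoro-3-geranyl-4,6-bis(methoxymethoxy)phenyl]-3-hydroxy-3-[4-(methoxymethoxy)phenyl]propan-1-one | COCOc1cc(OCOC)c(C(=O)C[C@H](O)c2ccc(OCOC)cc2)c(F)c1C/C=C(\C)CCC=C(C)C
A7 | alternative 3 | (2S)-8-geranyl-5,7-bis(methoxymethoxy)-2-[4-(methoxymethoxy)phenyl]chroman-4-one | COCOc1cc(OCOC)c2c(c1C/C=C(\C)CCC=C(C)C)O[C@H](c1ccc(OCOC)cc1)CC2=O
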